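**Strategy.** The target is cut at the C8–C6' biaryl bond into natural (+)-catechin (upper half) and a lower flavan grown from phloroglucinol. Everything rests on making the lower pyran ring (O1, C2, C3, C4, C4a, C8a) from a trans-2-aryl-3-(tosyloxymethyl)-2,3-dihydrobenzofuran. Ring A, whose carbon C4a (C3a of the furan) has O1, O5 and O7 ortho/para to it, bridges the exocyclic CH2 as a phenonium ion. Tosylate return at C3 then inserts that CH2 between C3 and C3a. One operation enlarges the five-membered ring and carries the trans C2/C3 relationship, with inversion at C3, into the (2R,3S) flavan. The precursor comes from a desymmetrising rhodium-carbenoid C–H insertion.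

Key step: step 9

Remark: the C8–C6' axis has three ortho substituents and no descriptor in the target; it is treated as freely rotating, so no axial control is planned. Flavan numbering (O1…C8a, primed B ring) is used for 1–3 and 16–21, dihydrobenzofuran numbering for 11–15.

**Step 1**
Reactants: 1 (+)-catechin
Product: 2 (2R,3S)-5,7-bis(benzyloxy)-2-[3,4-bis(benzyloxy)phenyl]chroman-3-ol
Conditions: BnBr (4.4 equiv), K2CO3, DMF, 0 °C to rt
Reagents that add atoms: benzyl bromide BrCc1ccccc1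
Why: Williamson etherification takes the four phenols and leaves the much less acidic 3-OH free; no stereocenter is touched.

**Step 2**
Reactants: 2
Product: 3 (2R,3S)-5,7-bis(benzyloxy)-2-[4,5-bis(benzyloxy)-2-bromophenyl]-6,8-dibromochroman-3-ol (6,8,6'-tribromide)
Conditions: NBS (3.2 equiv), CH2Cl2–MeCN, −20 °C to rt
Reagents that add atoms: N-bromosuccinimide O=C1CCC(=O)N1Br
Why: Electrophilic aromatic bromination should fill C8 and C6 of ring A first and then C6' of ring B (para to O3', the only unhindered activated site), so the third bromine marks the coupling site and the first two serve as blocking groups.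

**Step 3**
Reactants: 4 1,3,5-triacetoxybenzene; 5 3,4-bis(benzyloxy)benzyl chloride (3.3 equiv)
Product: 6 1,3,5-tris{[3,4-bis(benzyloxy)benzyl]oxy}benzene
Conditions: 5 (3.3 equiv), NaH (6.6 equiv), DMF, 0 °C; H2O (3.0 equiv) added slowly; rt
Reagents that add atoms: 3,4-bis(benzyloxy)benzyl chloride (compound 5, three equivalents are built into the product) ClCc1ccc(OCc2ccccc2)c(OCc2ccccc2)c1
Why: Threefold Williamson etherification with in-situ deacetylation releases each of the three phenoxides slowly and O-alkylates it at once with one molecule of 5, which suppresses the C-benzylation typical of free phloroglucinol.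

**Step 4**
Reactants: 6
Product: 7 2-bromo-1,3,5-tris{[3,4-bis(benzyloxy)benzyl]oxy}benzene
Conditions: NBS (1.0 equiv), CH2Cl2, −78 to 0 °C
Reagents that add atoms: N-bromosuccinimide O=C1CCC(=O)N1Br
Why: Electrophilic monobromination; the trialkoxybenzene core is far more nucleophilic than the dialkoxybenzyl rings and its three free positions are equivalent.

**Step 5**
Reactants: 7; 8 (2-tert-butoxy-2-oxoethyl)zinc bromide
Product: 9 tert-butyl 2-(2,4,6-tris{[3,4-bis(benzyloxy)benzyl]oxy}phenyl)acetate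
Conditions: Pd(dba)2 (2 mol %), P(t-Bu)3 (2 mol %), THF, rt to 60 °C
Reagents that add atoms: none
Why: Negishi-type coupling of the Reformatsky zinc enolate (palladium-catalysed ester α-arylation under neutral conditions) tolerates the two ortho ether groups.

**Step 6**
Reactants: 9
Product: 10 tert-butyl 2-diazo-2-(2,4,6-tris{[3,4-bis(benzyloxy)benzyl]oxy}phenyl)acetate
Conditions: p-ABSA, DBU, MeCN–CH2Cl2, rt
Reagents that add atoms: 4-acetamidobenzenesulfonyl azide CC(=O)Nc1ccc(cc1)S(=O)(=O)N=[N+]=[N-]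
Why: Regitz diazo transfer to the benzylic ester enolate gives the donor/acceptor aryl diazoacetate.

**Step 7**
Reactants: 10
Product: 12 tert-butyl (2S,3S)-2-[3,4-bis(benzyloxy)phenyl]-4,6-bis{[3,4-bis(benzyloxy)benzyl]oxy}-2,3-dihydrobenzofuran-3-carboxylate (trans ester), via cis ester 11 (not isolated)
Conditions: Rh2(PTTL)4 [dirhodium tetrakis(N-phthaloyl-tert-leucinate)] (1 mol %) of the enantiomeric series that gives the (2S) ester, toluene, −60 °C; then KOtBu (0.2 equiv), t-BuOH–THF, 0 °C to rt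
Reagents that add atoms: none
Why: Intramolecular rhodium-carbenoid 1,5 C–H insertion into one of the two equivalent ortho O–CH2Ar groups (a desymmetrisation) closes the dihydrofuran, the chiral carboxylate ligands choosing the benzylic hydrogen and so setting C2 as S, and base then epimerises the enolisable C3 so that both diastereomers converge on the more stable trans ester.

**Step 8**
Reactants: 12
Product: 13 [(2S,3R)-2-[3,4-bis(benzyloxy)phenyl]-4,6-bis{[3,4-bis(benzyloxy)benzyl]oxy}-2,3-dihydrobenzofuran-3-yl]methanol (trans)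
Conditions: LiAlH4, THF, 0 °C to rt
Reagents that add atoms: none
Why: Hydride reduction of the ester to the primary alcohol leaves ethers and both stereocenters untouched (the C3 descriptor changes only through CIP priorities).

**Step 9**
Reactants: 13
Product: 16 (2R,3S)-2-[3,4-bis(benzyloxy)phenyl]-5,7-bis{[3,4-bis(benzyloxy)benzyl]oxy}chroman-3-yl 4-methylbenzenesulfonate, via primary tosylate 14 (not isolated), via phenonium tosylate ion pair 15 (not isolated)
Conditions: Ts2O (1.2 equiv), 2,6-di-tert-butyl-4-methylpyridine (1.5 equiv), CH2Cl2, 0 °C; then MeNO2, 50 °C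
Reagents that add atoms: p-toluenesulfonic anhydride Cc1ccc(cc1)S(=O)(=O)OS(=O)(=O)c1ccc(C)cc1
Why: Tosylate 14 ionises with anchimeric assistance: C3a of the trialkoxy arene bridges C3 and the exocyclic CH2 to give the spirocyclopropane arenium ion pair 15, and tosylate return at ring carbon C3 cleaves C3–C3a and gives the chroman. The closest known reaction type is the Wagner–Meerwein 1,2-aryl shift through a phenonium ion with internal return of the sulfonate, as in the rearrangement of β-arylalkyl sulfonates and the ring expansion of benzocycloalkylmethyl systems. The six-membered ring is not closed by a heteroatom; it forms by 3-exo attack of the arene π system on CH2 followed by opening of the internal cyclopropane bond, a net insertion of CH2 between C3 and C3a. C2 is untouched and C3 is substituted with inversion (tosylate enters anti to the departing aryl carbon), which maps the trans dihydrobenzofuran onto the trans-diequatorial (2R,3S) flavan. The step needs capture at the ring carbon and not at CH2: return at CH2 only regenerates 14, whereas 16, a secondary ester in an unstrained ring, should be the more stable isomer and accumulate. Direct hydrolysis is avoided because water would be captured irreversibly at CH2, the hindered base, non-nucleophilic solvent and weakly nucleophilic tosylate leave the cation no other partner and spare the O-benzylic groups, and the reaction is stopped once 14 is consumed so that 16 does not ionise again through O1 participation.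

**Step 10**
Reactants: 16
Product: 17 (2R,3S)-2-[3,4-bis(benzyloxy)phenyl]-5,7-bis{[3,4-bis(benzyloxy)benzyl]oxy}chroman-3-ol
Conditions: Mg turnings, MeOH–THF, rt, sonication
Reagents that add atoms: none
Why: Single-electron (dissolving-metal) cleavage of the arenesulfonate S–O bond frees the alcohol with the C3–O bond intact, hence retention at C3.

**Step 11**
Reactants: 17
Product: 18 (2R,3S)-8-bromo-2-[3,4-bis(benzyloxy)phenyl]-5,7-bis{[3,4-bis(benzyloxy)benzyl]oxy}chroman-3-ol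
Conditions: NBS (1.0 equiv), CH2Cl2, −78 to 0 °C
Reagents that add atoms: N-bromosuccinimide O=C1CCC(=O)N1Br
Why: Electrophilic bromination of a 5,7-dialkoxyflavan goes to C8 (ortho to O1, less hindered than C6 between two ethers), the usual regiochemistry of protected catechins.

**Step 12**
Reactants: 18; 3
Product: 20 C8–C6' biaryl dimer (lower unit C8 of 17 bonded to C6' of the 6,8-dibromo upper unit of 3; both 3-OH free), via lithium aryl(triisopropoxy)borate 19 (not isolated)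
Conditions: B(OiPr)3, n-BuLi (2.1 equiv), THF, −78 °C; then 3, Pd(OAc)2 (5 mol %), SPhos, aq K3PO4, THF, 50 °C
Reagents that add atoms: none
Why: Bromine–lithium exchange with in-situ borate trapping, then Suzuki–Miyaura coupling in which oxidative addition should select the C6'–Br of 3 (one ortho substituent) over the two ring-A bromides flanked by two ethers; no stereocenter is affected.

**Step 13**
Reactants: 20
Product: 21 target, (2R,3S)-catechin-(6'→8)-(2R,3S)-catechin
Conditions: H2 (1 atm), Pd(OH)2/C, Et3N (2.2 equiv), THF–MeOH–H2O, rt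
Reagents that add atoms: none
Why: Catalytic hydrogenolysis cleaves all twelve O-benzylic C–O bonds (the dialkoxybenzyl ethers leave as 4-methylcatechol) and both C–Br bonds with triethylamine trapping HBr, while the flavan C2–O1 bonds survive as in standard procyanidin deprotections.

**Compound list**
1 | (+)-catechin | O[C@H]1Cc2c(O)cc(O)cc2O[C@@H]1c1ccc(O)c(O)c1 | starting material
2 | 5,7,3',4'-tetra-O-benzyl-(+)-catechin | O[C@H]1Cc2c(OCc3ccccc3)cc(OCc3ccccc3)cc2O[C@@H]1c1ccc(OCc2ccccc2)c(OCc2ccccc2)c1 | intermediate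
3 | 6,8,6'-tribromo-5,7,3',4'-tetra-O-benzyl-(+)-catechin | O[C@H]1Cc2c(OCc3ccccc3)c(Br)c(OCc3ccccc3)c(Br)c2O[C@@H]1c1cc(OCc2ccccc2)c(OCc2ccccc2)cc1Br | intermediate
4 | 1,3,5-triacetoxybenzene | CC(=O)Oc1cc(OC(C)=O)cc(OC(C)=O)c1 | starting material
5 | 3,4-bis(benzyloxy)benzyl chloride | ClCc1ccc(OCc2ccccc2)c(OCc2ccccc2)c1 | starting material
6 | 1,3,5-tris{[3,4-bis(benzyloxy)benzyl]oxy}benzene | c1c(OCc2ccc(OCc3ccccc3)c(OCc3ccccc3)c2)cc(OCc2ccc(OCc3ccccc3)c(OCc3ccccc3)c2)cc1OCc1ccc(OCc2ccccc2)c(OCc2ccccc2)c1 | intermediate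
7 | 2-bromo-1,3,5-tris{[3,4-bis(benzyloxy)benzyl]oxy}benzene | Brc1c(OCc2ccc(OCc3ccccc3)c(OCc3ccccc3)c2)cc(OCc2ccc(OCc3ccccc3)c(OCc3ccccc3)c2)cc1OCc1ccc(OCc2ccccc2)c(OCc2ccccc2)c1 | intermediate
8 | (2-tert-butoxy-2-oxoethyl)zinc bromide | Br[Zn]CC(=O)OC(C)(C)C | starting material
9 | tert-butyl 2-(2,4,6-tris{[3,4-bis(benzyloxy)benzyl]oxy}phenyl)acetate | CC(C)(C)OC(=O)Cc1c(OCc2ccc(OCc3ccccc3)c(OCc3ccccc3)c2)cc(OCc2ccc(OCc3ccccc3)c(OCc3ccccc3)c2)cc1OCc1ccc(OCc2ccccc2)c(OCc2ccccc2)c1 | intermediate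
10 | tert-butyl 2-diazo-2-(2,4,6-tris{[3,4-bis(benzyloxy)benzyl]oxy}phenyl)acetate | CC(C)(C)OC(=O)C(=[N+]=[N-])c1c(OCc2ccc(OCc3ccccc3)c(OCc3ccccc3)c2)cc(OCc2ccc(OCc3ccccc3)c(OCc3ccccc3)c2)cc1OCc1ccc(OCc2ccccc2)c(OCc2ccccc2)c1 | intermediate
11 | tert-butyl (2S,3R)-2-[3,4-bis(benzyloxy)phenyl]-4,6-bis{[3,4-bis(benzyloxy)benzyl]oxy}-2,3-dihydrobenzofuran-3-carboxylate (cis) | CC(C)(C)OC(=O)[C@H]1[C@@H](c3ccc(OCc4ccccc4)c(OCc4ccccc4)c3)Oc2cc(OCc3ccc(OCc4ccccc4)c(OCc4ccccc4)c3)cc(OCc3ccc(OCc4ccccc4)c(OCc4ccccc4)c3)c12 | intermediate (not isolated)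
12 | tert-butyl (2S,3S)-2-[3,4-bis(benzyloxy)phenyl]-4,6-bis{[3,4-bis(benzyloxy)benzyl]oxy}-2,3-dihydrobenzofuran-3-carboxylate (trans) | CC(C)(C)OC(=O)[C@@H]1[C@@H](c3ccc(OCc4ccccc4)c(OCc4ccccc4)c3)Oc2cc(OCc3ccc(OCc4ccccc4)c(OCc4ccccc4)c3)cc(OCc3ccc(OCc4ccccc4)c(OCc4ccccc4)c3)c12 | intermediate
13 | [(2S,3R)-2-[3,4-bis(benzyloxy)phenyl]-4,6-bis{[3,4-bis(benzyloxy)benzyl]oxy}-2,3-dihydrobenzofuran-3-yl]methanol (trans) | OC[C@@H]1[C@@H](c3ccc(OCc4ccccc4)c(OCc4ccccc4)c3)Oc2cc(OCc3ccc(OCc4ccccc4)c(OCc4ccccc4)c3)cc(OCc3ccc(OCc4ccccc4)c(OCc4ccccc4)c3)c12 | intermediate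
14 | p-toluenesulfonate of 13 | Cc1ccc(cc1)S(=O)(=O)OC[C@@H]1[C@@H](c3ccc(OCc4ccccc4)c(OCc4ccccc4)c3)Oc2cc(OCc3ccc(OCc4ccccc4)c(OCc4ccccc4)c3)cc(OCc3ccc(OCc4ccccc4)c(OCc4ccccc4)c3)c12 | intermediate (not isolated)
15 | phenonium ion pair: cyclopropane spiro-fused at C3a (CH2 bridging C3 and C3a), cationic trialkoxy-cyclohexadienyl ring, tosylate counter-ion | C1[C@@H]2[C@@H](c4ccc(OCc5ccccc5)c(OCc5ccccc5)c4)OC3=CC(=[O+]Cc4ccc(OCc5ccccc5)c(OCc5ccccc5)c4)C=C(OCc4ccc(OCc5ccccc5)c(OCc5ccccc5)c4)[C@@]123.Cc1ccc(cc1)S(=O)(=O)[O-] | intermediate (not isolated)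
16 | (2R,3S)-2-[3,4-bis(benzyloxy)phenyl]-5,7-bis{[3,4-bis(benzyloxy)benzyl]oxy}chroman-3-yl 4-methylbenzenesulfonate | Cc1ccc(cc1)S(=O)(=O)O[C@H]1Cc2c(OCc3ccc(OCc4ccccc4)c(OCc4ccccc4)c3)cc(OCc3ccc(OCc4ccccc4)c(OCc4ccccc4)c3)cc2O[C@@H]1c1ccc(OCc2ccccc2)c(OCc2ccccc2)c1 | intermediate
17 | (2R,3S)-2-[3,4-bis(benzyloxy)phenyl]-5,7-bis{[3,4-bis(benzyloxy)benzyl]oxy}chroman-3-ol | O[C@H]1Cc2c(OCc3ccc(OCc4ccccc4)c(OCc4ccccc4)c3)cc(OCc3ccc(OCc4ccccc4)c(OCc4ccccc4)c3)cc2O[C@@H]1c1ccc(OCc2ccccc2)c(OCc2ccccc2)c1 | intermediate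
18 | 8-bromo derivative of 17 | O[C@H]1Cc2c(OCc3ccc(OCc4ccccc4)c(OCc4ccccc4)c3)cc(OCc3ccc(OCc4ccccc4)c(OCc4ccccc4)c3)c(Br)c2O[C@@H]1c1ccc(OCc2ccccc2)c(OCc2ccccc2)c1 | intermediate
19 | dilithium 3-alkoxide / C8 triisopropoxyborate of 17 | [Li+].[Li+].[O-][C@H]1Cc2c(OCc3ccc(OCc4ccccc4)c(OCc4ccccc4)c3)cc(OCc3ccc(OCc4ccccc4)c(OCc4ccccc4)c3)c([B-](OC(C)C)(OC(C)C)OC(C)C)c2O[C@@H]1c1ccc(OCc2ccccc2)c(OCc2ccccc2)c1 | intermediate (not isolated)
20 | protected dimer: upper (2R,3S)-5,7-bis(benzyloxy)-6,8-dibromo-3-hydroxychroman-2-yl unit whose 4,5-bis(benzyloxy)phenyl ring is bonded at C6' to C8 of lower unit 17 | O[C@H]1Cc2c(OCc3ccccc3)c(Br)c(OCc3ccccc3)c(Br)c2O[C@@H]1c1cc(OCc2ccccc2)c(OCc2ccccc2)cc1-c1c(OCc2ccc(OCc3ccccc3)c(OCc3ccccc3)c2)cc(OCc2ccc(OCc3ccccc3)c(OCc3ccccc3)c2)c2c1O[C@H](c1ccc(OCc3ccccc3)c(OCc3ccccc3)c1)[C@@H](O)C2 | intermediate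
21 | target CNP0353739.1 | Oc1cc(O)c2c(c1)O[C@H](c1cc(O)c(O)cc1-c1c(O)cc(O)c3c1O[C@H](c1ccc(O)c(O)c1)[C@@H](O)C3)[C@@H](O)C2 | target

**Totals.** 13 steps; longest linear sequence 11 steps (steps 3–13, from 4 and 5 to 21).

**Steps most likely to fail**

Step 9. The ion pair may collapse only at the exocyclic CH2 (no net change). The arenium ion may also leak away by proton loss, hydride shift from C3 or O-debenzylation before tosylate reaches the ring carbon. The product may in turn ionise again with O1 participation and contract. The fallback sets out from 13 and no longer relies on stereospecific capture at C3; oxygen is reinstalled by elimination and hydroboration. CBr4/PPh3 should give the primary bromide F1. Warming with catalytic ZnBr2 in MeNO2 should let bromide shuttle through the bridged ion to the ring-expanded trans-3-bromoflavan F2. DBU in toluene at 80 °C should remove the anti-periplanar H-4 to give the (2S)-flav-3-ene F3 with C2 intact. Hydroboration–oxidation (BH3·THF; NaOH, H2O2) places boron at C3 anti to the 2-aryl group and rejoins the route at 17.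

Step 7. The chiral rhodium carboxylate may discriminate poorly between the enantiotopic benzylic hydrogens of a carbenoid twisted by two ortho substituents, or E1cB ring opening during the epimerisation may erode C2. The fallback sets out from 10 and replaces catalyst control by resolution. Rh2(OAc)4 followed by KOtBu should give the racemic trans ester F4, and LiAlH4 the racemic alcohol F5. Esterification with (S)-O-acetylmandelic acid (DCC, DMAP) gives two diastereomers that are separated by chromatography: the (2S,3R) acetylmandelate F6 and the (2R,3S) acetylmandelate F7, which is set aside. F6 is cleaved with K2CO3/MeOH to return to 13.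

Step 12. Protodeboronation of the doubly ortho-oxygenated borate may outrun transmetalation, or oxidative addition may fail to discriminate among the three C–Br bonds of 3. The fallback sets out from 2 and differentiates the coupling site by the halogen. NBS (2 equiv) should give the 6,8-dibromide F8, and NIS with catalytic TFA in MeCN the 6'-iodide F9. Coupling of borate 19 with F9 at room temperature proceeds through the far faster C–I oxidative addition and returns to 20.

**Further compounds**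
F1 | step 9 | (2S,3S)-3-(bromomethyl)-2-[3,4-bis(benzyloxy)phenyl]-4,6-bis{[3,4-bis(benzyloxy)benzyl]oxy}-2,3-dihydrobenzofuran | BrC[C@@H]1[C@@H](c3ccc(OCc4ccccc4)c(OCc4ccccc4)c3)Oc2cc(OCc3ccc(OCc4ccccc4)c(OCc4ccccc4)c3)cc(OCc3ccc(OCc4ccccc4)c(OCc4ccccc4)c3)c12
F2 | step 9 | (2R,3S)-3-bromo-2-[3,4-bis(benzyloxy)phenyl]-5,7-bis{[3,4-bis(benzyloxy)benzyl]oxy}chroman | Br[C@H]1Cc2c(OCc3ccc(OCc4ccccc4)c(OCc4ccccc4)c3)cc(OCc3ccc(OCc4ccccc4)c(OCc4ccccc4)c3)cc2O[C@@H]1c1ccc(OCc2ccccc2)c(OCc2ccccc2)c1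
F3 | step 9 | (2S)-2-[3,4-bis(benzyloxy)phenyl]-5,7-bis{[3,4-bis(benzyloxy)benzyl]oxy}-2H-chromene | C1=Cc2c(OCc3ccc(OCc4ccccc4)c(OCc4ccccc4)c3)cc(OCc3ccc(OCc4ccccc4)c(OCc4ccccc4)c3)cc2O[C@@H]1c1ccc(OCc2ccccc2)c(OCc2ccccc2)c1
F4 | step 7 | racemic trans ester (12 and its enantiomer) | CC(C)(C)OC(=O)[C@@H]1[C@@H](c3ccc(OCc4ccccc4)c(OCc4ccccc4)c3)Oc2cc(OCc3ccc(OCc4ccccc4)c(OCc4ccccc4)c3)cc(OCc3ccc(OCc4ccccc4)c(OCc4ccccc4)c3)c12.CC(C)(C)OC(=O)[C@H]1[C@H](c3ccc(OCc4ccccc4)c(OCc4ccccc4)c3)Oc2cc(OCc3ccc(OCc4ccccc4)c(OCc4ccccc4)c3)cc(OCc3ccc(OCc4ccccc4)c(OCc4ccccc4)c3)c12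
F5 | step 7 | racemic trans alcohol (13 and its enantiomer) | OC[C@@H]1[C@@H](c3ccc(OCc4ccccc4)c(OCc4ccccc4)c3)Oc2cc(OCc3ccc(OCc4ccccc4)c(OCc4ccccc4)c3)cc(OCc3ccc(OCc4ccccc4)c(OCc4ccccc4)c3)c12.OC[C@H]1[C@H](c3ccc(OCc4ccccc4)c(OCc4ccccc4)c3)Oc2cc(OCc3ccc(OCc4ccccc4)c(OCc4ccccc4)c3)cc(OCc3ccc(OCc4ccccc4)c(OCc4ccccc4)c3)c12
F6 | step 7 | (S)-O-acetylmandelate ester of 13 | CC(=O)O[C@H](C(=O)OC[C@@H]1[C@@H](c3ccc(OCc4ccccc4)c(OCc4ccccc4)c3)Oc2cc(OCc3ccc(OCc4ccccc4)c(OCc4ccccc4)c3)cc(OCc3ccc(OCc4ccccc4)c(OCc4ccccc4)c3)c12)c1ccccc1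
F7 | step 7 | (S)-O-acetylmandelate ester of the (2R,3S) enantiomer of 13 | CC(=O)O[C@H](C(=O)OC[C@H]1[C@H](c3ccc(OCc4ccccc4)c(OCc4ccccc4)c3)Oc2cc(OCc3ccc(OCc4ccccc4)c(OCc4ccccc4)c3)cc(OCc3ccc(OCc4ccccc4)c(OCc4ccccc4)c3)c12)c1ccccc1
F8 | step 12 | 6,8-dibromo-5,7,3',4'-tetra-O-benzyl-(+)-catechin | O[C@H]1Cc2c(OCc3ccccc3)c(Br)c(OCc3ccccc3)c(Br)c2O[C@@H]1c1ccc(OCc2ccccc2)c(OCc2ccccc2)c1
F9 | step 12 | 6,8-dibromo-6'-iodo-5,7,3',4'-tetra-O-benzyl-(+)-catechin | O[C@H]1Cc2c(OCc3ccccc3)c(Br)c(OCc3ccccc3)c(Br)c2O[C@@H]1c1cc(OCc2ccccc2)c(OCc2ccccc2)cc1I
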